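**Retrosynthetic overview**

1. Target ⇐ tetraol: 7,13-diacetylation while the cis-9,10-diol is masked in the flask as a phenylboronate.
2. Oxocane (the only ring, formed last) ⇐ ring expansion of a 2,3,5-trisubstituted oxolane: Ag(I)-triggered O–C6 bond formation gives a bicyclic oxonium, which the neighbouring O-Boc group opens at C9.
3. Oxolane (formed first) ⇐ 5-exo opening of a (12S,13S)-epoxide by the C9 hydroxyl of a syn-1,3-diol.
4. C7–C8 bond ⇐ Cornforth-controlled lithium aldol of a C8–C15 epoxy methyl ketone with a C1–C7 (S)-α-chloroaldehyde.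
5. Fragments ⇐ pent-1-ene + ethyl glyoxylate (ene, MeMgBr, Boc, Shi) and (Z)-1,2-dichloroethene + TMS-acetylene + 2-(2-bromoethyl)-1,3-dioxolane (Sonogashira, Fe-Kumada, α-chlorination).

Assumption: atoms are numbered along the C15 chain (C1 = alkyne terminus, C15 = ethyl CH3), the target SMILES reads as 3Z,6R,7R,9R,10S,12R,13S, and each chiral catalyst named is the enantiomer taken to give the stated configuration (its antipode is used if the sense is opposite).

**Route**

Step 1
Reactants: 1 (Z)-1,2-dichloroethene; 2 ethynyltrimethylsilane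
Product: 3 (Z)-(4-chlorobut-3-en-1-yn-1-yl)trimethylsilane
Conditions: 1 (5 equiv), Pd(PPh3)4 (5 mol %), CuI (10 mol %), n-BuNH2, Et2O, rt
Reagents that add atoms: none
Why: Sonogashira coupling of a vinyl chloride; excess dichloroethene stops at mono-coupling and the Z geometry is retained.

Step 2
Reactants: 3 (Z)-(4-chlorobut-3-en-1-yn-1-yl)trimethylsilane; 4 2-(2-bromoethyl)-1,3-dioxolane
Product: 7 (Z)-7-(trimethylsilyl)hept-4-en-6-ynal, via Grignard reagent 5 (not isolated), via dioxolane acetal 6 (not isolated)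
Conditions: 4, Mg, THF, 25 °C; then 3, Fe(acac)3 (5 mol %), THF–NMP, 0 °C; then 2 M HCl, THF, rt
Reagents that add atoms: water, O
Why: Iron-catalysed Kumada sp2–sp3 coupling of an alkenyl chloride with an alkyl Grignard keeps the Z-enyne, and aqueous acid then hydrolyses the acetal.

Step 3
Reactants: 7 (Z)-7-(trimethylsilyl)hept-4-en-6-ynal
Product: 8 (2S,4Z)-2-chloro-7-(trimethylsilyl)hept-4-en-6-ynal
Conditions: NCS, 2,5-diphenylpyrrolidine (10 mol %, enantiomer giving 2S), CH2Cl2, 0 °C; used crude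
Reagents that add atoms: N-chlorosuccinimide, O=C1CCC(=O)N1Cl
Why: Enamine-catalysed α-chlorination of an aldehyde; the chiral pyrrolidine shields one enamine face and sets C6 (as the 2S chloride).

Step 4
Reactants: 9 pent-1-ene; 10 ethyl glyoxylate
Product: 11 ethyl (2S,4E)-2-hydroxyhept-4-enoate
Conditions: [Cu((S,S)-t-Bu-box)(H2O)2](SbF6)2 (10 mol %), 9 (excess), CH2Cl2, 0 °C → rt
Reagents that add atoms: none
Why: Catalytic enantioselective glyoxylate–ene reaction; the chelated glyoxylate is attacked on one face, setting C10 (S) and the 12E alkene.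

Step 5
Reactants: 11 ethyl (2S,4E)-2-hydroxyhept-4-enoate
Product: 13 (3S,5E)-3-hydroxyoct-5-en-2-one, via Weinreb amide 12 (not isolated)
Conditions: MeNHOMe·HCl, i-PrMgCl, THF, −20 °C; then MeMgBr, 0 °C; aq NH4Cl
Reagents that add atoms: methylmagnesium bromide, C[Mg]Br
Why: One-pot Weinreb ketone synthesis; the magnesium chelate stops at the ketone and the magnesium alkoxide protects the α-stereocentre.

Step 6
Reactants: 13 (3S,5E)-3-hydroxyoct-5-en-2-one
Product: 14 tert-butyl (3S,5E)-2-oxooct-5-en-3-yl carbonate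
Conditions: Boc2O, DMAP (10 mol %), CH2Cl2, 0 °C
Reagents that add atoms: di-tert-butyl dicarbonate, CC(C)(C)OC(=O)OC(=O)OC(C)(C)C
Why: DMAP-catalysed O-acylation installs the carbonate that later acts as the internal nucleophile.

Step 7
Reactants: 14 tert-butyl (3S,5E)-2-oxooct-5-en-3-yl carbonate
Product: 15 tert-butyl (2S)-1-[(2S,3S)-3-ethyloxiran-2-yl]-3-oxobutan-2-yl carbonate
Conditions: ent-Shi ketone (30 mol %), Oxone, K2CO3, Bu4NHSO4, MeCN–DMM–aq buffer (pH 10.5), 0 °C
Reagents that add atoms: potassium peroxymonosulfate (Oxone), [K+].[O-]S(=O)(=O)OO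
Why: Shi epoxidation of the only alkene, a trans-disubstituted one; the chiral dioxirane (spiro transition state) sets the (12S,13S)-epoxide under reagent control.

Step 8
Reactants: 15 tert-butyl (2S)-1-[(2S,3S)-3-ethyloxiran-2-yl]-3-oxobutan-2-yl carbonate; 8 (2S,4Z)-2-chloro-7-(trimethylsilyl)hept-4-en-6-ynal
Product: 17 (3Z,6S,7R,10S,12S,13S)-10-[(tert-butoxycarbonyl)oxy]-6-chloro-12,13-epoxy-7-hydroxy-1-(trimethylsilyl)pentadec-3-en-1-yn-9-one, via lithium enolate 16 (not isolated)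
Conditions: LDA (1.05 equiv), THF, −78 °C; then 8, −78 °C, 30 min; AcOH
Reagents that add atoms: none
Why: Lithium aldol of a methyl ketone with an α-chloroaldehyde; the Cornforth transition state gives the 1,2-anti chlorohydrin, setting C7 (R) next to the (6S)-chloride.

Step 9
Reactants: 17 (3Z,6S,7R,10S,12S,13S)-10-[(tert-butoxycarbonyl)oxy]-6-chloro-12,13-epoxy-7-hydroxy-1-(trimethylsilyl)pentadec-3-en-1-yn-9-one
Product: 19 tert-butyl (2S,3S,5R)-2-[(2R,3S,5Z)-3-chloro-2-hydroxy-8-(trimethylsilyl)oct-5-en-7-yn-1-yl]-5-[(1S)-1-hydroxypropyl]oxolan-3-yl carbonate, via epoxy diol 18 (not isolated)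
Conditions: Et2BOMe, THF–MeOH, −78 °C; NaBH4; MeOH co-evaporation; then CSA (10 mol %), CH2Cl2, 0 °C
Reagents that add atoms: none
Why: Narasaka–Prasad reduction through the boron chelate gives the 7,9-syn diol (C9 S); acid-catalysed 5-exo epoxide opening by the C9 hydroxyl inverts C12 to R and frees the (13S)-alcohol.

Step 10
Reactants: 19 tert-butyl (2S,3S,5R)-2-[(2R,3S,5Z)-3-chloro-2-hydroxy-8-(trimethylsilyl)oct-5-en-7-yn-1-yl]-5-[(1S)-1-hydroxypropyl]oxolan-3-yl carbonate
Product: 22 (3Z,6R,7R,9R,10S,12R,13S)-6,12-epoxy-7,13-dihydroxy-1-(trimethylsilyl)pentadec-3-en-1-yne-9,10-diyl carbonate, via bicyclic oxonium triflate 20 (not isolated), via tert-butoxydioxolanylium triflate 21 (not isolated)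
Conditions: AgOTf (3 equiv), 2,6-di-tert-butyl-4-methylpyridine (3 equiv), 4 Å MS, CH2Cl2, −40 °C → rt
Reagents that add atoms: none
Why: Proposed new method: Ag(I) abstracts the secondary chloride with anchimeric assistance from the oxolane oxygen (5-exo, inversion at C6) to give the cis-fused 1-oxoniabicyclo[3.3.0]octane 20, whose ring-fusion carbon C9 is opened with inversion by the carbonyl oxygen of the adjacent tert-butyl carbonate (then loss of isobutene), so the oxolane expands by three atoms to the oxocane and C9 (R) is set as the cis-9,10-carbonate; the closest known reaction types are the bromonium-induced ring expansion of tetrahydrofurans to eight-membered bromoethers through oxonium ions with carbonate termination, and silver-promoted chlorohydrin cycloetherification.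

Step 11
Reactants: 22 (3Z,6R,7R,9R,10S,12R,13S)-6,12-epoxy-7,13-dihydroxy-1-(trimethylsilyl)pentadec-3-en-1-yne-9,10-diyl carbonate
Product: 23 (3Z,6R,7R,9R,10S,12R,13S)-6,12-epoxypentadec-3-en-1-yne-7,9,10,13-tetrol
Conditions: K2CO3 (0.3 equiv), MeOH, rt
Reagents that add atoms: none
Why: Base-catalysed methanolysis cleaves the cyclic carbonate and the alkynyl–silicon bond in one operation without touching any stereocentre.

Step 12
Reactants: 23 (3Z,6R,7R,9R,10S,12R,13S)-6,12-epoxypentadec-3-en-1-yne-7,9,10,13-tetrol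
Product: 26 (3Z,6R,7R,9R,10S,12R,13S)-6,12-epoxy-9,10-dihydroxypentadec-3-en-1-yne-7,13-diyl diacetate, via phenylboronate 24 (not isolated), via diacetyl phenylboronate 25 (not isolated)
Conditions: PhB(OH)2 (1.05 equiv), pyridine, 4 Å MS, rt; then Ac2O, DMAP (cat.), 0 °C → rt; then pinacol, MeOH–H2O, rt
Reagents that add atoms: acetic anhydride, CC(=O)OC(C)=O
Why: Transient boronate protection: only the cis-9,10-diol forms a five-membered boronate, the two remaining alcohols are acetylated, and transesterification with pinacol frees the diol.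

**Compound list**

1 | (Z)-1,2-dichloroethene | Cl/C=C\Cl | starting material
2 | ethynyltrimethylsilane | C#C[Si](C)(C)C | starting material
3 | (Z)-(4-chlorobut-3-en-1-yn-1-yl)trimethylsilane | Cl/C=C\C#C[Si](C)(C)C | intermediate
4 | 2-(2-bromoethyl)-1,3-dioxolane | BrCCC1OCCO1 | starting material
5 | [2-(1,3-dioxolan-2-yl)ethyl]magnesium bromide (Grignard reagent) | Br[Mg]CCC1OCCO1 | intermediate (not isolated)
6 | (Z)-2-[6-(trimethylsilyl)hex-3-en-5-yn-1-yl]-1,3-dioxolane (dioxolane acetal) | C[Si](C)(C)C#C/C=C\CCC1OCCO1 | intermediate (not isolated)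
7 | (Z)-7-(trimethylsilyl)hept-4-en-6-ynal | O=CCC/C=C\C#C[Si](C)(C)C | intermediate
8 | (2S,4Z)-2-chloro-7-(trimethylsilyl)hept-4-en-6-ynal | O=C[C@@H](Cl)C/C=C\C#C[Si](C)(C)C | intermediate
9 | pent-1-ene | C=CCCC | starting material
10 | ethyl glyoxylate | CCOC(=O)C=O | starting material
11 | ethyl (2S,4E)-2-hydroxyhept-4-enoate | CCOC(=O)[C@@H](O)C/C=C/CC | intermediate
12 | (2S,4E)-2-hydroxy-N-methoxy-N-methylhept-4-enamide (Weinreb amide) | CON(C)C(=O)[C@@H](O)C/C=C/CC | intermediate (not isolated)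
13 | (3S,5E)-3-hydroxyoct-5-en-2-one | CC(=O)[C@@H](O)C/C=C/CC | intermediate
14 | tert-butyl (3S,5E)-2-oxooct-5-en-3-yl carbonate | CC(=O)[C@@H](OC(=O)OC(C)(C)C)C/C=C/CC | intermediate
15 | tert-butyl (2S)-1-[(2S,3S)-3-ethyloxiran-2-yl]-3-oxobutan-2-yl carbonate | CC(=O)[C@@H](OC(=O)OC(C)(C)C)C[C@@H]1O[C@H]1CC | intermediate
16 | lithium enolate of 15 (terminal, C8) | [Li]OC(=C)[C@@H](OC(=O)OC(C)(C)C)C[C@@H]1O[C@H]1CC | intermediate (not isolated)
17 | (3Z,6S,7R,10S,12S,13S)-10-[(tert-butoxycarbonyl)oxy]-6-chloro-12,13-epoxy-7-hydroxy-1-(trimethylsilyl)pentadec-3-en-1-yn-9-one | C[Si](C)(C)C#C/C=C\C[C@H](Cl)[C@H](O)CC(=O)[C@@H](OC(=O)OC(C)(C)C)C[C@@H]1O[C@H]1CC | intermediate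
18 | (3Z,6S,7R,9S,10S,12S,13S)-6-chloro-12,13-epoxy-7,9-dihydroxy-1-(trimethylsilyl)pentadec-3-en-1-yn-10-yl tert-butyl carbonate (epoxy diol) | C[Si](C)(C)C#C/C=C\C[C@H](Cl)[C@H](O)C[C@H](O)[C@@H](OC(=O)OC(C)(C)C)C[C@@H]1O[C@H]1CC | intermediate (not isolated)
19 | tert-butyl (2S,3S,5R)-2-[(2R,3S,5Z)-3-chloro-2-hydroxy-8-(trimethylsilyl)oct-5-en-7-yn-1-yl]-5-[(1S)-1-hydroxypropyl]oxolan-3-yl carbonate | C[Si](C)(C)C#C/C=C\C[C@H](Cl)[C@H](O)C[C@@H]1O[C@@H]([C@@H](O)CC)C[C@@H]1OC(=O)OC(C)(C)C | intermediate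
20 | cis-fused 1-oxoniabicyclo[3.3.0]octane triflate: O+ bonded to C6, C9 and C12 (6R,7R,9S,10S,12R,13S; 7-OH, 10-OBoc, 13-OH, TMS-enyne side chain) | C[Si](C)(C)C#C/C=C\C[C@@H]1[C@H](O)C[C@H]2[C@@H](OC(=O)OC(C)(C)C)C[C@H]([C@@H](O)CC)[O+]12.[O-]S(=O)(=O)C(F)(F)F | intermediate (not isolated)
21 | oxocane (6R,7R,9R,10S,12R,13S) carrying a 2-tert-butoxy-1,3-dioxolan-2-ylium ring across O9/O10, triflate | C[Si](C)(C)C#C/C=C\C[C@H]1O[C@@H]([C@@H](O)CC)C[C@@H]2OC(OC(C)(C)C)=[O+][C@@H]2C[C@H]1O.[O-]S(=O)(=O)C(F)(F)F | intermediate (not isolated)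
22 | (3Z,6R,7R,9R,10S,12R,13S)-6,12-epoxy-7,13-dihydroxy-1-(trimethylsilyl)pentadec-3-en-1-yne-9,10-diyl carbonate | C[Si](C)(C)C#C/C=C\C[C@H]1O[C@@H]([C@@H](O)CC)C[C@@H]2OC(=O)O[C@@H]2C[C@H]1O | intermediate
23 | (3Z,6R,7R,9R,10S,12R,13S)-6,12-epoxypentadec-3-en-1-yne-7,9,10,13-tetrol | C#C/C=C\C[C@H]1O[C@@H]([C@@H](O)CC)C[C@H](O)[C@H](O)C[C@H]1O | intermediate
24 | (3Z,6R,7R,9R,10S,12R,13S)-6,12-epoxy-9,10-[(phenylboranediyl)bis(oxy)]pentadec-3-en-1-yne-7,13-diol (phenylboronate) | C#C/C=C\C[C@H]1O[C@@H]([C@@H](O)CC)C[C@@H]2OB(c3ccccc3)O[C@@H]2C[C@H]1O | intermediate (not isolated)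
25 | (3Z,6R,7R,9R,10S,12R,13S)-6,12-epoxy-9,10-[(phenylboranediyl)bis(oxy)]pentadec-3-en-1-yne-7,13-diyl diacetate (diacetyl phenylboronate) | C#C/C=C\C[C@H]1O[C@@H]([C@H](CC)OC(C)=O)C[C@@H]2OB(c3ccccc3)O[C@@H]2C[C@H]1OC(C)=O | intermediate (not isolated)
26 | (3Z,6R,7R,9R,10S,12R,13S)-6,12-epoxy-9,10-dihydroxypentadec-3-en-1-yne-7,13-diyl diacetate (CNP0314743.1) | C#C/C=C\C[C@H]1O[C@@H]([C@H](CC)OC(C)=O)C[C@H](O)[C@H](O)C[C@H]1OC(C)=O | target

**Step count**

Total: 12 steps. Longest linear sequence: 9 steps (steps 4–12); the other branch (steps 1–3) joins at step 8.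

**Three steps most likely to fail**

Step 10 (the proposed new ring expansion). Risks are competing epoxide formation from the chlorohydrin, a hydride shift after ionisation, or capture of the oxonium ion by triflate. The fallback uses known reaction types only; it sets out from 14 and returns at 23. Ketone 14 (alkene not yet epoxidised) is taken through the same LDA aldol with 8 and the same Et2BOMe/NaBH4 reduction, giving the dienyl aldol adduct F1 and then the syn-diol F2. AgOTf/Ag2O in THF (silver-promoted chlorohydrin cycloetherification) closes the C9 hydroxyl onto C6 with inversion to give the 2,5-trans-oxolane F3. BDSB (Et2SBr·SbCl5Br, MeNO2, −25 °C) then effects the bromonium-induced ring expansion with carbonate termination, giving the bromo-oxocane carbonate F4 (bromine at C13, anti to the new C12–O bond). AgOAc in AcOH replaces the bromide by acetate with retention through participation of the ring oxygen, giving the 13-acetate F5; opening of the oxiranium at C12 instead would be the main side reaction. K2CO3/MeOH cleaves acetate, carbonate and silyl group to give 23.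

Step 8 (aldol of the epoxide- and carbonate-bearing ketone). Risks are carbonate transfer to the enolate, attack of the enolate on the epoxide, or erosion of the α-stereocentres. The fallback introduces the epoxide after the C–C bond is made; it sets out from 14 and returns at 19. LDA aldol of 14 with 8 gives the dienyl aldol adduct F1 and Narasaka–Prasad reduction gives the syn-diol F2. Shi epoxidation (ent-Shi ketone, Oxone, pH 10.5, 0 °C) attacks the trans-dialkyl alkene in preference to the Z-enyne alkene and gives 18, which closes to 19 with catalytic CSA.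

Step 12 (one-pot boronate-masked diacetylation). Risks are incomplete or misplaced boronate formation, or acetyl migration when the boronate is released. The fallback uses a stable acetal; it sets out from 23 and returns at 26. 2,2-Dimethoxypropane with PPTS in acetone gives the cis-9,10-acetonide F6; Ac2O, pyridine and DMAP give the diacetate acetonide F7; 80% aqueous AcOH at 40 °C removes the acetonide to give 26.

**Further compounds**

F1 | step 8 | (3Z,6S,7R,10S,12E)-10-[(tert-butoxycarbonyl)oxy]-6-chloro-7-hydroxy-1-(trimethylsilyl)pentadeca-3,12-dien-1-yn-9-one | C[Si](C)(C)C#C/C=C\C[C@H](Cl)[C@H](O)CC(=O)[C@@H](OC(=O)OC(C)(C)C)C/C=C/CC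
F2 | step 8 | (3Z,6S,7R,9S,10S,12E)-6-chloro-7,9-dihydroxy-1-(trimethylsilyl)pentadeca-3,12-dien-1-yn-10-yl tert-butyl carbonate | C[Si](C)(C)C#C/C=C\C[C@H](Cl)[C@H](O)C[C@H](O)[C@@H](OC(=O)OC(C)(C)C)C/C=C/CC
F3 | step 10 | tert-butyl (1S,3E)-1-[(2S,4R,5R)-4-hydroxy-5-[(2Z)-5-(trimethylsilyl)pent-2-en-4-yn-1-yl]oxolan-2-yl]hex-3-en-1-yl carbonate | C[Si](C)(C)C#C/C=C\C[C@H]1O[C@H]([C@@H](OC(=O)OC(C)(C)C)C/C=C/CC)C[C@H]1O
F4 | step 10 | (3Z,6R,7R,9R,10S,12R,13S)-13-bromo-6,12-epoxy-7-hydroxy-1-(trimethylsilyl)pentadec-3-en-1-yne-9,10-diyl carbonate | C[Si](C)(C)C#C/C=C\C[C@H]1O[C@@H]([C@@H](Br)CC)C[C@@H]2OC(=O)O[C@@H]2C[C@H]1O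
F5 | step 10 | (3Z,6R,7R,9R,10S,12R,13S)-13-acetoxy-6,12-epoxy-7-hydroxy-1-(trimethylsilyl)pentadec-3-en-1-yne-9,10-diyl carbonate | C[Si](C)(C)C#C/C=C\C[C@H]1O[C@@H]([C@H](CC)OC(C)=O)C[C@@H]2OC(=O)O[C@@H]2C[C@H]1O
F6 | step 12 | (3Z,6R,7R,9R,10S,12R,13S)-6,12-epoxy-9,10-(isopropylidenedioxy)pentadec-3-en-1-yne-7,13-diol | C#C/C=C\C[C@H]1O[C@@H]([C@@H](O)CC)C[C@@H]2OC(C)(C)O[C@@H]2C[C@H]1O
F7 | step 12 | (3Z,6R,7R,9R,10S,12R,13S)-6,12-epoxy-9,10-(isopropylidenedioxy)pentadec-3-en-1-yne-7,13-diyl diacetate | C#C/C=C\C[C@H]1O[C@@H]([C@H](CC)OC(C)=O)C[C@@H]2OC(C)(C)O[C@@H]2C[C@H]1OC(C)=O
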